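**Strategy.** Ring C of the liquiritigenin half is read as a β-lactone in disguise: O1–C2–C3–C4(=O) maps onto O–C4–C3–C2(=O) of a cis-3,4-disubstituted oxetan-2-one, a temporary ring absent from the target. In one flask the aryloxide of a resorcinol monoether opens this lactone at its benzylic carbon with inversion (O1–C2), and the freed carboxyl acylates the ring carbon para to the benzyloxy group (C4–C4a), a formal [3+3] annulation. The precursor is a β-lactone that already carries the naringenin half, itself made by the same lactone/annulation pair. Two catalyst-set benzylic centres (C2, C2'') then fix C3 and C3'' as their trans partners.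

Key step: step 5

Assumption: O-trimethylsilylquinine is taken as the pseudoenantiomeric alkaloid catalyst that gives the R benzylic carbon of the cis-lactones, by analogy with quinine-type ketene–aldehyde cycloadditions; should the sense be opposite, O-trimethylsilylquinidine is used in steps 1 and 4 with no other change.

Notation: Bpin = 4,4,5,5-tetramethyl-1,3,2-dioxaborolan-2-yl. The para-boryl group is a non-donating placeholder for the 4'-hydroxyl of each ring B, so that the benzylic carbons substitute without ionising; it is oxidised to OH in step 6.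

Step 1
Reactants: 1 methyl 4-chloro-4-oxobutanoate; 2 4-(Bpin)benzaldehyde
Product: 4 methyl 2-[(2R,3R)-4-oxo-2-[4-(Bpin)phenyl]oxetan-3-yl]acetate (cis-β-lactone), via ketene methyl 4-oxobut-3-enoate 3 (not isolated)
Conditions: O-trimethylsilylquinine (10 mol %), LiClO4, i-Pr2NEt, CH2Cl2/Et2O, −78 °C
Reagents that add atoms: none
Why: Alkaloid/lithium salt-catalysed acyl halide–aldehyde cyclocondensation (ketene–aldehyde [2+2] of the Wynberg/Nelson type), in which the catalyst-bound (Z)-ammonium enolate of ketene 3 adds to the LiClO4-activated aldehyde through a closed transition state, so that the catalyst sets lactone C3 as R and the cis ring closure sets the benzylic carbon as R.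

Step 2
Reactants: 4 cis-β-lactone; 5 3,5-bis(benzyloxy)phenol
Product: 7 methyl 2-[(2S,3R)-5,7-bis(benzyloxy)-4-oxo-2-[4-(Bpin)phenyl]-3,4-dihydro-2H-chromen-3-yl]acetate, via aryloxy acid 6 (not isolated)
Conditions: KN(SiMe3)2, 18-crown-6, THF, 0 °C to rt; then evaporate, (CF3CO)2O, CH2Cl2, 0 °C to rt
Reagents that add atoms: none
Why: SN2 alkyl–oxygen opening of the β-lactone by the potassium aryloxide inverts the benzylic carbon to S (the non-donating boryl group keeps the substitution from ionising), and the freed acid then closes the pyranone ring by intramolecular Friedel–Crafts acylation of the doubly activated ring carbon ortho to the ether oxygen, the untouched α-carbon becoming the 2,3-trans (3R) centre.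

Step 3
Reactants: 7 flavanone methyl ester
Product: 8 2-[(2S,3R)-5,7-bis(benzyloxy)-4-oxo-2-[4-(Bpin)phenyl]-3,4-dihydro-2H-chromen-3-yl]acetic acid
Conditions: Me3SnOH, ClCH2CH2Cl, 70 °C; 5% aq HCl wash
Reagents that add atoms: trimethyltin hydroxide (C[Sn](C)(C)O)
Why: Trimethyltin hydroxide cleaves the methyl ester by a near-neutral acyl substitution (tin hydroxide ester hydrolysis), so no enolate forms that could open the pyranone ring or epimerise C2''.

Step 4
Reactants: 8 flavanonylacetic acid; 2 4-(Bpin)benzaldehyde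
Product: 11 (3R,4R)-3-[(2S,3R)-5,7-bis(benzyloxy)-4-oxo-2-[4-(Bpin)phenyl]-3,4-dihydro-2H-chromen-3-yl]-4-[4-(Bpin)phenyl]oxetan-2-one, via acid chloride 9 (not isolated), via ketene 10 (not isolated)
Conditions: (COCl)2, DMF (cat.), CH2Cl2, 0 °C to rt, evaporate; then 2, O-trimethylsilylquinine (15 mol %), LiClO4, i-Pr2NEt, CH2Cl2/Et2O, −78 to −40 °C
Reagents that add atoms: none
Why: Acid chloride formation followed by the same alkaloid-catalysed ketene–aldehyde cyclocondensation as in step 1, in which the catalyst-bound enolate of ketene 10 adds to 2 and sets lactone C3 and C4 as R,R (cis) under catalyst control, the hindered electron-rich flavanone ketone being no competitor for the aldehyde and C3'' remaining in its thermodynamically preferred trans position.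

Step 5
Reactants: 11 flavanone-substituted cis-β-lactone; 12 3-(benzyloxy)phenol
Product: 14 (2S,3R)-7-(benzyloxy)-3-[(2S,3R)-5,7-bis(benzyloxy)-4-oxo-2-[4-(Bpin)phenyl]-3,4-dihydro-2H-chromen-3-yl]-2-[4-(Bpin)phenyl]-2,3-dihydro-4H-chromen-4-one, via aryloxy acid 13 (not isolated)
Conditions: KN(SiMe3)2, 18-crown-6, THF, 0 °C to rt; then evaporate, (CF3CO)2O, CF3SO3H (5 mol %), CH2Cl2, 0 °C
Reagents that add atoms: none
Why: The potassium aryloxide of 12 attacks the strained lactone at its benzylic carbon (alkyl–oxygen cleavage, SN2), which forms O1–C2 with inversion and frees carboxylate 13; trifluoroacetic anhydride then converts the carboxylate into a mixed anhydride that acylates the arene carbon para to the benzyloxy group, which forms C4–C4a. The closest known chemistry is the classical chromanone synthesis from β-lactones and phenols (phenoxide ring opening, then intramolecular Friedel–Crafts acylation), run here in one flask on a 3,4-disubstituted lactone. Ring C closes in the acylation stage by 6-exo-trig attack of C4a on the anhydride carbonyl; the lactone opening itself is intermolecular. C2 becomes S because the R benzylic centre of the cis-lactone is inverted, and C3 keeps the R configuration set in step 4, which is also the thermodynamically preferred 2,3-trans arrangement, so any epimerisation at C3 or C3'' is self-correcting. The step needs alkyl– over acyl–oxygen cleavage, substitution without ionisation and para-regioselective acylation: ring strain and a soft, weakly basic aryloxide (carbonyl attack is reversible) favour the first, the electron-poor boryl-substituted aryl group suppresses benzylic ionisation, and the benzyloxy group directs acylation to its para position, while the ketone-deactivated ring A of the naringenin half and the borylated rings B do not compete.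

Step 6
Reactants: 14 bis-boronate biflavanone
Product: 15 (2S,3R)-7-(benzyloxy)-3-[(2S,3R)-5,7-bis(benzyloxy)-2-(4-hydroxyphenyl)-4-oxo-3,4-dihydro-2H-chromen-3-yl]-2-(4-hydroxyphenyl)-2,3-dihydro-4H-chromen-4-one
Conditions: Me3NO, CH2Cl2, rt; then aq NH4Cl
Reagents that add atoms: trimethylamine N-oxide (C[N+](C)(C)[O-])
Why: Amine N-oxide ipso-hydroxylation of both aryl boronates (1,2-aryl shift from boron to oxygen, then hydrolysis of the aryl borate) runs under neutral conditions and keeps the new phenols masked as borates until work-up, so the base-sensitive flavanone stereocentres are not touched.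

Step 7
Reactants: 15 tri-O-benzyl biflavanone
Product: 16 (2S,3R)-3-[(2S,3R)-5,7-dihydroxy-2-(4-hydroxyphenyl)-4-oxo-3,4-dihydro-2H-chromen-3-yl]-7-hydroxy-2-(4-hydroxyphenyl)-2,3-dihydro-4H-chromen-4-one (target)
Conditions: H2 (1 atm), Pd/C, EtOAc/MeOH, rt
Reagents that add atoms: none
Why: Hydrogenolysis of the three aryl benzyl ethers over palladium on carbon is neutral and should free the remaining phenols without enolising or opening either pyranone ring, so all four stereocentres are retained.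

**Compound list**

1 | methyl 4-chloro-4-oxobutanoate | COC(=O)CCC(Cl)=O | starting material
2 | 4-(4,4,5,5-tetramethyl-1,3,2-dioxaborolan-2-yl)benzaldehyde | O=Cc1ccc(cc1)B1OC(C)(C)C(C)(C)O1 | starting material
3 | methyl 4-oxobut-3-enoate (ketene, not isolated) | COC(=O)CC=C=O | intermediate
4 | methyl 2-[(2R,3R)-4-oxo-2-[4-(Bpin)phenyl]oxetan-3-yl]acetate (cis-β-lactone) | COC(=O)C[C@H]1C(=O)O[C@H]1c1ccc(cc1)B1OC(C)(C)C(C)(C)O1 | intermediate
5 | 3,5-bis(benzyloxy)phenol | Oc1cc(OCc2ccccc2)cc(OCc2ccccc2)c1 | starting material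
6 | (2R,3S)-3-[3,5-bis(benzyloxy)phenoxy]-2-(2-methoxy-2-oxoethyl)-3-[4-(Bpin)phenyl]propanoic acid (formed as its potassium salt, not isolated) | COC(=O)C[C@@H](C(=O)O)[C@H](Oc1cc(OCc2ccccc2)cc(OCc2ccccc2)c1)c1ccc(cc1)B1OC(C)(C)C(C)(C)O1 | intermediate
7 | methyl 2-[(2S,3R)-5,7-bis(benzyloxy)-4-oxo-2-[4-(Bpin)phenyl]-3,4-dihydro-2H-chromen-3-yl]acetate | COC(=O)C[C@H]1C(=O)c2c(OCc3ccccc3)cc(OCc3ccccc3)cc2O[C@@H]1c1ccc(cc1)B1OC(C)(C)C(C)(C)O1 | intermediate
8 | 2-[(2S,3R)-5,7-bis(benzyloxy)-4-oxo-2-[4-(Bpin)phenyl]-3,4-dihydro-2H-chromen-3-yl]acetic acid | OC(=O)C[C@H]1C(=O)c2c(OCc3ccccc3)cc(OCc3ccccc3)cc2O[C@@H]1c1ccc(cc1)B1OC(C)(C)C(C)(C)O1 | intermediate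
9 | 2-[(2S,3R)-5,7-bis(benzyloxy)-4-oxo-2-[4-(Bpin)phenyl]-3,4-dihydro-2H-chromen-3-yl]acetyl chloride (not isolated) | ClC(=O)C[C@H]1C(=O)c2c(OCc3ccccc3)cc(OCc3ccccc3)cc2O[C@@H]1c1ccc(cc1)B1OC(C)(C)C(C)(C)O1 | intermediate
10 | (2S,3R)-5,7-bis(benzyloxy)-3-(2-oxoethenyl)-2-[4-(Bpin)phenyl]-2,3-dihydro-4H-chromen-4-one (ketene, not isolated) | O=C=C[C@H]1C(=O)c2c(OCc3ccccc3)cc(OCc3ccccc3)cc2O[C@@H]1c1ccc(cc1)B1OC(C)(C)C(C)(C)O1 | intermediate
11 | (3R,4R)-3-[(2S,3R)-5,7-bis(benzyloxy)-4-oxo-2-[4-(Bpin)phenyl]-3,4-dihydro-2H-chromen-3-yl]-4-[4-(Bpin)phenyl]oxetan-2-one | O=C1O[C@@H](c2ccc(cc2)B2OC(C)(C)C(C)(C)O2)[C@H]1[C@H]1C(=O)c2c(OCc3ccccc3)cc(OCc3ccccc3)cc2O[C@@H]1c1ccc(cc1)B1OC(C)(C)C(C)(C)O1 | intermediate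
12 | 3-(benzyloxy)phenol | Oc1cccc(OCc2ccccc2)c1 | starting material
13 | (2R,3S)-3-[3-(benzyloxy)phenoxy]-2-[(2S,3R)-5,7-bis(benzyloxy)-4-oxo-2-[4-(Bpin)phenyl]-3,4-dihydro-2H-chromen-3-yl]-3-[4-(Bpin)phenyl]propanoic acid (formed as its potassium salt, not isolated) | OC(=O)[C@@H]([C@H](Oc1cccc(OCc2ccccc2)c1)c1ccc(cc1)B1OC(C)(C)C(C)(C)O1)[C@H]1C(=O)c2c(OCc3ccccc3)cc(OCc3ccccc3)cc2O[C@@H]1c1ccc(cc1)B1OC(C)(C)C(C)(C)O1 | intermediate
14 | (2S,3R)-7-(benzyloxy)-3-[(2S,3R)-5,7-bis(benzyloxy)-4-oxo-2-[4-(Bpin)phenyl]-3,4-dihydro-2H-chromen-3-yl]-2-[4-(Bpin)phenyl]-2,3-dihydro-4H-chromen-4-one | O=C1c2ccc(OCc3ccccc3)cc2O[C@H](c2ccc(cc2)B2OC(C)(C)C(C)(C)O2)[C@H]1[C@H]1C(=O)c2c(OCc3ccccc3)cc(OCc3ccccc3)cc2O[C@@H]1c1ccc(cc1)B1OC(C)(C)C(C)(C)O1 | intermediate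
15 | (2S,3R)-7-(benzyloxy)-3-[(2S,3R)-5,7-bis(benzyloxy)-2-(4-hydroxyphenyl)-4-oxo-3,4-dihydro-2H-chromen-3-yl]-2-(4-hydroxyphenyl)-2,3-dihydro-4H-chromen-4-one | O=C1c2ccc(OCc3ccccc3)cc2O[C@H](c2ccc(O)cc2)[C@H]1[C@H]1C(=O)c2c(OCc3ccccc3)cc(OCc3ccccc3)cc2O[C@@H]1c1ccc(O)cc1 | intermediate
16 | (2S,3R)-3-[(2S,3R)-5,7-dihydroxy-2-(4-hydroxyphenyl)-4-oxo-3,4-dihydro-2H-chromen-3-yl]-7-hydroxy-2-(4-hydroxyphenyl)-2,3-dihydro-4H-chromen-4-one | O=C1c2ccc(O)cc2O[C@H](c2ccc(O)cc2)[C@H]1[C@H]1C(=O)c2c(O)cc(O)cc2O[C@@H]1c1ccc(O)cc1 | target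

Total step count: 7. Longest linear sequence: 7 steps (1 to 16).

**Steps most likely to fail**

Step 5 (key step). The aryloxide may attack the lactone carbonyl instead of C4 (acyl–oxygen cleavage followed by retro-aldol loss of the aldehyde), or substitution at the hindered benzylic carbon may be so slow that base-induced opening of the naringenin pyranone ring competes. Fallback: setting out from 11, the lactone is opened at the acyl carbon with allyl alcohol and catalytic La(OtBu)3 to give, with retention, the syn-β-hydroxy allyl ester F1. F1 is etherified with 12 under Mitsunobu conditions (PPh3, DIAD, toluene, 0 °C), which invert the carbinol carbon without any free aryloxide and give the allyl ester of the aryloxy acid F2. Pd(PPh3)4 and morpholine then remove the allyl group and deliver acid 13, where the route is rejoined for the anhydride stage of step 5.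

Step 4. The γ-keto acid chloride 9 may close to a cyclic pseudo-chloride or enol lactone instead of forming ketene 10, or catalyst and substrate may be mismatched so that facial selectivity is poor. Fallback: the second lactone is built before the first pyranone ring is closed. Setting out from acid 6 (isolated by acidic work-up after the first stage of step 2), esterification with tert-butyl 2,2,2-trichloroacetimidate gives the tert-butyl methyl diester F3, and Me3SnOH frees the side-chain acid F4. Oxalyl chloride gives the acid chloride F5, whose ketene F6 undergoes the same alkaloid-catalysed cyclocondensation with 2 to give the ketone-free cis-lactone F7. Opening with the potassium aryloxide of 12 gives the aryloxy acid F8. In the same flask CF3CO2H/(CF3CO)2O with catalytic CF3SO3H cleaves the tert-butyl ester to the diacid F9 and closes both pyranone rings by double Friedel–Crafts acylation, rejoining the route at 14.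

Step 2. The same acyl–oxygen cleavage and retro-aldol fragmentation as in step 5 may occur, or the acylation stage may stall. Fallback: setting out from 4, La(OtBu)3-catalysed opening with allyl alcohol gives the hydroxy diester F10, used at once so that the free hydroxyl does not lactonise onto the methyl ester. Mitsunobu etherification with 5 (PPh3, DIAD) gives the aryl ether diester F11 with inversion, and Pd(PPh3)4/morpholine deallylation returns acid 6, from which step 2 continues with the anhydride stage.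

Further compounds
F1 | step 5 | prop-2-en-1-yl (2R,3R)-2-[(2S,3R)-5,7-bis(benzyloxy)-4-oxo-2-[4-(Bpin)phenyl]-3,4-dihydro-2H-chromen-3-yl]-3-hydroxy-3-[4-(Bpin)phenyl]propanoate | C=CCOC(=O)[C@@H]([C@@H](O)c1ccc(cc1)B1OC(C)(C)C(C)(C)O1)[C@H]1C(=O)c2c(OCc3ccccc3)cc(OCc3ccccc3)cc2O[C@@H]1c1ccc(cc1)B1OC(C)(C)C(C)(C)O1
F2 | step 5 | prop-2-en-1-yl (2R,3S)-3-[3-(benzyloxy)phenoxy]-2-[(2S,3R)-5,7-bis(benzyloxy)-4-oxo-2-[4-(Bpin)phenyl]-3,4-dihydro-2H-chromen-3-yl]-3-[4-(Bpin)phenyl]propanoate | C=CCOC(=O)[C@@H]([C@H](Oc1cccc(OCc2ccccc2)c1)c1ccc(cc1)B1OC(C)(C)C(C)(C)O1)[C@H]1C(=O)c2c(OCc3ccccc3)cc(OCc3ccccc3)cc2O[C@@H]1c1ccc(cc1)B1OC(C)(C)C(C)(C)O1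
F3 | step 4 | 1-tert-butyl 4-methyl (2R)-2-[(S)-[3,5-bis(benzyloxy)phenoxy][4-(Bpin)phenyl]methyl]butanedioate | COC(=O)C[C@@H](C(=O)OC(C)(C)C)[C@H](Oc1cc(OCc2ccccc2)cc(OCc2ccccc2)c1)c1ccc(cc1)B1OC(C)(C)C(C)(C)O1
F4 | step 4 | (3R)-3-[(S)-[3,5-bis(benzyloxy)phenoxy][4-(Bpin)phenyl]methyl]-4-tert-butoxy-4-oxobutanoic acid | OC(=O)C[C@@H](C(=O)OC(C)(C)C)[C@H](Oc1cc(OCc2ccccc2)cc(OCc2ccccc2)c1)c1ccc(cc1)B1OC(C)(C)C(C)(C)O1
F5 | step 4 | tert-butyl (2R)-2-[(S)-[3,5-bis(benzyloxy)phenoxy][4-(Bpin)phenyl]methyl]-4-chloro-4-oxobutanoate | ClC(=O)C[C@@H](C(=O)OC(C)(C)C)[C@H](Oc1cc(OCc2ccccc2)cc(OCc2ccccc2)c1)c1ccc(cc1)B1OC(C)(C)C(C)(C)O1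
F6 | step 4 | tert-butyl (2R)-2-[(S)-[3,5-bis(benzyloxy)phenoxy][4-(Bpin)phenyl]methyl]-4-oxobut-3-enoate (ketene) | O=C=C[C@@H](C(=O)OC(C)(C)C)[C@H](Oc1cc(OCc2ccccc2)cc(OCc2ccccc2)c1)c1ccc(cc1)B1OC(C)(C)C(C)(C)O1
F7 | step 4 | tert-butyl (2R,3S)-3-[3,5-bis(benzyloxy)phenoxy]-2-[(2R,3R)-4-oxo-2-[4-(Bpin)phenyl]oxetan-3-yl]-3-[4-(Bpin)phenyl]propanoate | O=C1O[C@@H](c2ccc(cc2)B2OC(C)(C)C(C)(C)O2)[C@H]1[C@@H](C(=O)OC(C)(C)C)[C@H](Oc1cc(OCc2ccccc2)cc(OCc2ccccc2)c1)c1ccc(cc1)B1OC(C)(C)C(C)(C)O1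
F8 | step 4 | (2R,3R)-2-[(S)-[3-(benzyloxy)phenoxy][4-(Bpin)phenyl]methyl]-3-[(S)-[3,5-bis(benzyloxy)phenoxy][4-(Bpin)phenyl]methyl]-4-tert-butoxy-4-oxobutanoic acid | OC(=O)[C@@H]([C@H](Oc1cccc(OCc2ccccc2)c1)c1ccc(cc1)B1OC(C)(C)C(C)(C)O1)[C@@H](C(=O)OC(C)(C)C)[C@H](Oc1cc(OCc2ccccc2)cc(OCc2ccccc2)c1)c1ccc(cc1)B1OC(C)(C)C(C)(C)O1
F9 | step 4 | (2R,3R)-2-[(S)-[3-(benzyloxy)phenoxy][4-(Bpin)phenyl]methyl]-3-[(S)-[3,5-bis(benzyloxy)phenoxy][4-(Bpin)phenyl]methyl]butanedioic acid | OC(=O)[C@@H]([C@H](Oc1cccc(OCc2ccccc2)c1)c1ccc(cc1)B1OC(C)(C)C(C)(C)O1)[C@@H](C(=O)O)[C@H](Oc1cc(OCc2ccccc2)cc(OCc2ccccc2)c1)c1ccc(cc1)B1OC(C)(C)C(C)(C)O1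
F10 | step 2 | 4-methyl 1-prop-2-en-1-yl (2R)-2-[(R)-hydroxy[4-(Bpin)phenyl]methyl]butanedioate | COC(=O)C[C@@H](C(=O)OCC=C)[C@@H](O)c1ccc(cc1)B1OC(C)(C)C(C)(C)O1
F11 | step 2 | 4-methyl 1-prop-2-en-1-yl (2R)-2-[(S)-[3,5-bis(benzyloxy)phenoxy][4-(Bpin)phenyl]methyl]butanedioate | COC(=O)C[C@@H](C(=O)OCC=C)[C@H](Oc1cc(OCc2ccccc2)cc(OCc2ccccc2)c1)c1ccc(cc1)B1OC(C)(C)C(C)(C)O1
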